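## Retrosynthetic overview

1. The only ring, the 1,2-dioxane O1–O2–C3–C4–C5–C6, is opened at two bonds in one retrosynthetic step: C3–O2 (retro peroxy-Michael, C3 being β to the ester carbonyl C1) and the C6 peroxyketal (ketone + H2O2 + MeOH). This leads back to an achiral, acyclic C22 keto-enoate.
2. Enabling feature: C6 carries two oxygens (ring O1 and the exocyclic OMe), so it is at the ketone oxidation level and can epimerise through a ring peroxycarbenium ion. In the target the OMe is cis to the C3 side chain, that is, axial OMe (anomeric) with both carbon chains equatorial. This is the thermodynamic C6 epimer, so only C3 needs kinetic (catalyst) control.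
3. The keto-enoate comes from a Sonogashira coupling (C11–C12) of an (E)-vinyl iodide (C12–C22, distal alkyne masked as its silyl derivative) with a C1–C11 alkynyl keto-enoate; the silyl group is removed before the peroxide is made.
4. The C1–C11 fragment comes from hex-5-ynoic acid by Weinreb ketone synthesis (C5–C6) with an acetal Grignard reagent, acetal hydrolysis and Wittig olefination (C2=C3). The vinyl iodide comes from dec-9-yn-1-ol by C-silylation, oxidation and Takai olefination.
5. Ring order: there is one ring, and it is closed in the last step by a three-component union of ketone, hydrogen peroxide and methanol.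

Key step: step 10

Remark (assumption): the sense of induction of the squaramide catalyst in step 10 cannot be predicted for this new substrate class. The quinine-derived catalyst is written; its quinidine-derived pseudo-enantiomer is to be taken if the opposite sense is found.

## Route

Step 1
Reactants: 1 dec-9-yn-1-ol
Product: 3 10-(trimethylsilyl)dec-9-yn-1-ol, via bis-silyl ether 2 (not isolated)
Conditions: n-BuLi (2.2 equiv), THF, −78 °C; TMSCl (2.3 equiv), −78 °C to rt; then 1 M aq. HCl, rt
Reagents that add atoms: chlorotrimethylsilane, C[Si](C)(C)Cl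
Why: Double deprotonation (O–H and acetylenic C–H) and double silylation should give 2, from which dilute acid cleaves only the labile O–Si bond (standard C-silylation of a terminal alkyne).

Step 2
Reactants: 3 10-(trimethylsilyl)dec-9-yn-1-ol
Product: 4 10-(trimethylsilyl)dec-9-ynal
Conditions: TEMPO (10 mol%), PhI(OAc)2 (1.1 equiv), CH2Cl2, rt
Reagents that add atoms: none
Why: The oxoammonium-mediated TEMPO/PhI(OAc)2 oxidation of a primary alcohol should stop at the aldehyde and leave the silyl alkyne untouched.

Step 3
Reactants: 4 10-(trimethylsilyl)dec-9-ynal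
Product: 5 [(10E)-11-iodoundec-10-en-1-yn-1-yl]trimethylsilane
Conditions: CrCl2 (6 equiv), CHI3 (2 equiv), 1,4-dioxane/THF, 0 °C to rt
Reagents that add atoms: iodoform, IC(I)I
Why: In the Takai olefination the geminal dichromium species from CHI3 and divalent chromium adds to the aldehyde and eliminates to the (E)-vinyl iodide, which sets the C12=C13 geometry while the silyl alkyne is inert.

Step 4
Reactants: 6 hex-5-ynoic acid
Product: 7 N-methoxy-N-methylhex-5-ynamide
Conditions: MeNHOMe·HCl, EDC·HCl, N-methylmorpholine, CH2Cl2, 0 °C to rt
Reagents that add atoms: N,O-dimethylhydroxylamine hydrochloride, CNOC.Cl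
Why: Carbodiimide-mediated amidation should give the Weinreb amide with the terminal alkyne as a spectator.

Step 5
Reactants: 7 N-methoxy-N-methylhex-5-ynamide; 8 [2-(1,3-dioxolan-2-yl)ethyl]magnesium bromide (commercial THF solution)
Product: 9 1-(1,3-dioxolan-2-yl)oct-7-yn-3-one
Conditions: 8 (2.3 equiv), THF, 0 °C to rt; aq. NH4Cl
Reagents that add atoms: none
Why: In the Weinreb ketone synthesis the N-methoxy-N-methyl amide stops the addition at the ketone level, the first equivalent of 8 being consumed by the acetylenic C–H (restored on quench) and the dioxolane being stable to the Grignard reagent.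

Step 6
Reactants: 9 1-(1,3-dioxolan-2-yl)oct-7-yn-3-one
Product: 10 4-oxonon-8-ynal
Conditions: 2 M aq. HCl, THF, rt; product used crude at once
Reagents that add atoms: water, O
Why: Acid-catalysed acetal hydrolysis should unmask the aldehyde without touching the ketone or the alkyne.

Step 7
Reactants: 10 4-oxonon-8-ynal; 11 methyl (triphenylphosphoranylidene)acetate
Product: 12 methyl (2E)-6-oxoundec-2-en-10-ynoate
Conditions: 11 (1.1 equiv), CH2Cl2, rt
Reagents that add atoms: none
Why: The Wittig olefination with a stabilised ylide should react only at the aldehyde, not the ketone, and give the (E)-enoate.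

Step 8
Reactants: 5 [(10E)-11-iodoundec-10-en-1-yn-1-yl]trimethylsilane; 12 methyl (2E)-6-oxoundec-2-en-10-ynoate
Product: 13 methyl (2E,12E)-6-oxo-22-(trimethylsilyl)docosa-2,12-diene-10,21-diynoate
Conditions: Pd(PPh3)2Cl2 (3 mol%), CuI (6 mol%), Et3N, THF (degassed), rt
Reagents that add atoms: none
Why: The Sonogashira coupling of the (E)-vinyl iodide with the only free terminal alkyne should proceed at rt with retention of alkene geometry, the distal alkyne being masked as its silyl derivative and the ketone and enoate being tolerated.

Step 9
Reactants: 13 methyl (2E,12E)-6-oxo-22-(trimethylsilyl)docosa-2,12-diene-10,21-diynoate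
Product: 14 methyl (2E,12E)-6-oxodocosa-2,12-diene-10,21-diynoate
Conditions: AgNO3 (10 mol%), acetone/H2O, rt, dark
Reagents that add atoms: none
Why: Silver-catalysed protodesilylation of the alkynylsilane is neutral, so the base-sensitive keto-enoate should not suffer conjugate addition or intramolecular Michael reaction.

Step 10
Reactants: 14 methyl (2E,12E)-6-oxodocosa-2,12-diene-10,21-diynoate
Product: 18 methyl 2-[(3S,6R)-6-[(6E)-hexadec-6-ene-4,15-diyn-1-yl]-6-methoxy-1,2-dioxan-3-yl]acetate (target), via hydroperoxy ketal 15 (not isolated), via C6-epimeric peroxyketal 16 (not isolated), via peroxycarbenium ion 17 (not isolated)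
Conditions: (a) urea·H2O2 (5 equiv), Sc(OTf)3 (10 mol%), MeOH, 0 °C to rt, then Et2O/H2O wash and solvent exchange; (b) 3-{[3,5-bis(trifluoromethyl)phenyl]amino}-4-{[(8α,9S)-6′-methoxycinchonan-9-yl]amino}cyclobut-3-ene-1,2-dione (quinine-derived squaramide, C32H28F6N4O3, 10 mol%), CH2Cl2, −20 °C; (c) camphor-10-sulfonic acid (30 mol%), MeOH, rt
Reagents that add atoms: hydrogen peroxide, OO (used as urea–hydrogen peroxide, NC(N)=O.OO); methanol, CO
Why: Proposed new method: Sc(OTf)3 activates only the C6 ketone of 14 toward addition of H2O2 and MeOH to give racemic methoxy hydroperoxide 15, whose OOH group (more acidic and, through the alpha effect, more nucleophilic than an alcohol) is then deprotonated by the quinuclidine nitrogen of the squaramide catalyst while the two squaramide N–H bonds hold the enoate carbonyl, so that the terminal peroxide oxygen adds to C3 (intramolecular peroxy-Michael addition) and the enolate is protonated. The closest known reaction types are the achiral Et2NH/CF3CH2OH cyclisation of hydroperoxy ketals onto enoates, for which the catalyst unites amine and hydrogen-bond donor in one chiral molecule, and the bifunctional-organocatalyst enantioselective intramolecular oxa-Michael addition of alcohols to enoates; an enantioselective variant with a hydroperoxide nucleophile has not been shown, hence the label. The 1,2-dioxane closes by 6-exo-trig attack of O2 on C3. C3 (S) is set by the catalyst, which should select the same enoate face in both enantiomers of 15 and so give 18 together with its C6 epimer 16; C6 (R) is then set under thermodynamic control, because camphorsulfonic acid in MeOH ionises the C6–OMe bond to the ring peroxycarbenium ion 17 and methanol returns reversibly until the epimer with axial OMe (anomeric effect) and both carbon chains equatorial, which is 18, dominates, while C3 is untouched by acid. The step needs chemoselective perketalisation (only the ketone is electrophilic enough under the Lewis acid; enoate, enyne and terminal alkyne are inert), no background cyclisation (none is expected without base, and excess H2O2 is washed out before the amine catalyst is added), and catalyst control over the remote C6 centre, which its 1,4-distance from C3 and the flexibility of the open chain should make weak.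

## Compound list

1 | dec-9-yn-1-ol | C#CCCCCCCCCO | starting material
2 | trimethyl{[10-(trimethylsilyl)dec-9-yn-1-yl]oxy}silane (bis-silyl ether) | C[Si](C)(C)C#CCCCCCCCCO[Si](C)(C)C | intermediate
3 | 10-(trimethylsilyl)dec-9-yn-1-ol | C[Si](C)(C)C#CCCCCCCCCO | intermediate
4 | 10-(trimethylsilyl)dec-9-ynal | C[Si](C)(C)C#CCCCCCCCC=O | intermediate
5 | [(10E)-11-iodoundec-10-en-1-yn-1-yl]trimethylsilane | C[Si](C)(C)C#CCCCCCCC/C=C/I | intermediate
6 | hex-5-ynoic acid | C#CCCCC(=O)O | starting material
7 | N-methoxy-N-methylhex-5-ynamide | C#CCCCC(=O)N(C)OC | intermediate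
8 | [2-(1,3-dioxolan-2-yl)ethyl]magnesium bromide | Br[Mg]CCC1OCCO1 | starting material
9 | 1-(1,3-dioxolan-2-yl)oct-7-yn-3-one | C#CCCCC(=O)CCC1OCCO1 | intermediate
10 | 4-oxonon-8-ynal | C#CCCCC(=O)CCC=O | intermediate
11 | methyl (triphenylphosphoranylidene)acetate | COC(=O)C=P(c1ccccc1)(c1ccccc1)c1ccccc1 | starting material
12 | methyl (2E)-6-oxoundec-2-en-10-ynoate | C#CCCCC(=O)CC/C=C/C(=O)OC | intermediate
13 | methyl (2E,12E)-6-oxo-22-(trimethylsilyl)docosa-2,12-diene-10,21-diynoate | C[Si](C)(C)C#CCCCCCCC/C=C/C#CCCCC(=O)CC/C=C/C(=O)OC | intermediate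
14 | methyl (2E,12E)-6-oxodocosa-2,12-diene-10,21-diynoate | C#CCCCCCCC/C=C/C#CCCCC(=O)CC/C=C/C(=O)OC | intermediate
15 | methyl (2E,12E)-6-hydroperoxy-6-methoxydocosa-2,12-diene-10,21-diynoate (racemic at C6) | C#CCCCCCCC/C=C/C#CCCCC(OC)(OO)CC/C=C/C(=O)OC | intermediate
16 | methyl 2-[(3S,6S)-6-[(6E)-hexadec-6-ene-4,15-diyn-1-yl]-6-methoxy-1,2-dioxan-3-yl]acetate (C6 epimer) | C#CCCCCCCC/C=C/C#CCCC[C@@]1(OC)CC[C@@H](CC(=O)OC)OO1 | intermediate
17 | (3S)-6-[(6E)-hexadec-6-ene-4,15-diyn-1-yl]-3-(2-methoxy-2-oxoethyl)-4,5-dihydro-3H-1,2-dioxin-1-ium (ring peroxycarbenium ion) | C#CCCCCCCC/C=C/C#CCCCC1=[O+]O[C@H](CC(=O)OC)CC1 | intermediate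
18 | methyl 2-[(3S,6R)-6-[(6E)-hexadec-6-ene-4,15-diyn-1-yl]-6-methoxy-1,2-dioxan-3-yl]acetate | C#CCCCCCCC/C=C/C#CCCC[C@]1(OC)CC[C@@H](CC(=O)OC)OO1 | target

## Summary

Total step count: 10.
Longest linear sequence: 7 steps (steps 4, 5, 6, 7, 8, 9, 10, from hex-5-ynoic acid); the vinyl iodide branch (steps 1 to 3) joins at step 8.

## Steps most likely to fail, with fallbacks

Step 10 (proposed new method). What may go wrong: insufficient catalyst control at C3, for example the mismatched enantiomer of 15 cyclising through the other enoate face, which after equilibration would erode the enantiomeric purity; or oxidation of the catalyst amine by the hydroperoxide, stalling turnover. The fallback uses known chemistry only, sets out from 14 and comes back at 18. Compound 14 is perketalised as in stage (a) to 15. The ring is then closed with the established achiral conditions, Et2NH in CF3CH2OH at rt. This should give all four stereoisomers: 16, 18, and their enantiomers methyl 2-[(3R,6R)-6-[(6E)-hexadec-6-ene-4,15-diyn-1-yl]-6-methoxy-1,2-dioxan-3-yl]acetate F1 and methyl 2-[(3R,6S)-6-[(6E)-hexadec-6-ene-4,15-diyn-1-yl]-6-methoxy-1,2-dioxan-3-yl]acetate F2. Camphorsulfonic acid in MeOH should then convert 16 into 18 and F1 into F2. The resulting racemate is resolved by preparative HPLC on a chiral stationary phase (amylose tris(3,5-dimethylphenylcarbamate)), which delivers 18 at the cost of half the material.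

Step 6. What may go wrong: acid-induced cyclodehydration to a furan or aldol self-condensation of the 1,4-keto aldehyde as it is released. The fallback generates the aldehyde under neutral oxidative conditions and traps it in the same flask; it sets out from 7 and comes back at 12. (3-Bromopropoxy)(tert-butyl)dimethylsilane and Mg in THF give {3-[(tert-butyldimethylsilyl)oxy]propyl}magnesium bromide F3. Addition of F3 (2.3 equiv) to 7 should give 1-[(tert-butyldimethylsilyl)oxy]non-8-yn-4-one F4. TBAF/AcOH in THF then frees 1-hydroxynon-8-yn-4-one F5 (in equilibrium with its cyclic hemiketal). Oxidation of F5 with IBX in DMSO in the presence of ylide 11 (tandem oxidation–Wittig) forms 10 only transiently and should give 12 directly.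

Step 9. What may go wrong: stalled turnover through precipitation of the silver acetylide, or, if harsher basic desilylation has to be used, conjugate addition to the enoate and intramolecular Michael reaction of the ketone enolate. The fallback moves the desilylation to a robust intermediate; it sets out from 5 and 9 and comes back at 14. Sonogashira coupling of 5 with 9 (Pd(PPh3)2Cl2, CuI, Et3N, THF) should give (9E)-1-(1,3-dioxolan-2-yl)-19-(trimethylsilyl)nonadec-9-ene-7,18-diyn-3-one F6. K2CO3 in MeOH removes the silyl group to give (9E)-1-(1,3-dioxolan-2-yl)nonadec-9-ene-7,18-diyn-3-one F7. Aqueous HCl in THF releases (10E)-4-oxoicos-10-ene-8,19-diynal F8, and Wittig olefination with 11 should give 14.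

## Further compounds

F1 | step 10 | methyl 2-[(3R,6R)-6-[(6E)-hexadec-6-ene-4,15-diyn-1-yl]-6-methoxy-1,2-dioxan-3-yl]acetate | C#CCCCCCCC/C=C/C#CCCC[C@]1(OC)CC[C@H](CC(=O)OC)OO1
F2 | step 10 | methyl 2-[(3R,6S)-6-[(6E)-hexadec-6-ene-4,15-diyn-1-yl]-6-methoxy-1,2-dioxan-3-yl]acetate | C#CCCCCCCC/C=C/C#CCCC[C@@]1(OC)CC[C@H](CC(=O)OC)OO1
F3 | step 6 | {3-[(tert-butyldimethylsilyl)oxy]propyl}magnesium bromide | Br[Mg]CCCO[Si](C)(C)C(C)(C)C
F4 | step 6 | 1-[(tert-butyldimethylsilyl)oxy]non-8-yn-4-one | C#CCCCC(=O)CCCO[Si](C)(C)C(C)(C)C
F5 | step 6 | 1-hydroxynon-8-yn-4-one | C#CCCCC(=O)CCCO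
F6 | step 9 | (9E)-1-(1,3-dioxolan-2-yl)-19-(trimethylsilyl)nonadec-9-ene-7,18-diyn-3-one | C[Si](C)(C)C#CCCCCCCC/C=C/C#CCCCC(=O)CCC1OCCO1
F7 | step 9 | (9E)-1-(1,3-dioxolan-2-yl)nonadec-9-ene-7,18-diyn-3-one | C#CCCCCCCC/C=C/C#CCCCC(=O)CCC1OCCO1
F8 | step 9 | (10E)-4-oxoicos-10-ene-8,19-diynal | C#CCCCCCCC/C=C/C#CCCCC(=O)CCC=O
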